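With the core numbered as a tetrahydroindole (pyrrole ring A: N1, C2, C3, C3a, C7a; carbocycle B: C4–C7; azepine C spanning N1 and C7), the plan rests on cutting C7a–C7 and C6–C5. The C7a–C7 bond lies in rings B and C and C7, C6, C5 are adjacent stereocentres, so one amine-catalysed intramolecular Diels–Alder reaction closes both rings and sets all three: an enal tethered to N1 adds across the pyrrole C7a=C3a bond and a C4=C5 benzyloxyvinyl group, after which a proton moves from C7a to C4 and ring A is aromatic again. The precursor is an N-(7-oxohept-5-enyl)-4-(2-benzyloxyvinyl)pyrrole bearing a methyl ester at C2, a spectator that blocks the second α-carbon and tempers the pyrrole.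

Key step: step 5

Remarks on the chemistry
- Assumption: the target SMILES is read as the single enantiomer 4S,5R,6R,7R, ring D α-carbon S, ring E 2R,4S (oxolane numbering).
- Further labels: ring D is the lactone fused at C4–C5, ring E the lactone on C2, C8–C11 the azepine CH2 groups from C7 to N1. Tricyclic compounds are named as 4,5,6,7-tetrahydroindoles with a 1,7-butano bridge.
- The C5 configuration made in step 5 is not carried to the target, because C5 passes through a ketone in step 8. Only the E enol ether is taken into step 5, so that one diastereomer is handled.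
- The C2 ester stays on until step 12, so that every intermediate before that is a deactivated, air-stable pyrrole.

Step 1
Reactants: 1 methyl 4-formyl-1H-pyrrole-2-carboxylate; 2 5-bromopentan-1-ol
Product: 3 methyl 4-formyl-1-(5-hydroxypentyl)-1H-pyrrole-2-carboxylate
Conditions: K2CO3, DMF, 60 °C
Reagents that add atoms: none
Why: N-alkylation (SN2): carbonate deprotonates only the pyrrole N–H, which the ester and formyl groups acidify, so the pyrrolide displaces the primary bromide while the free hydroxyl stays untouched.

Step 2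
Reactants: 3 methyl 4-formyl-1-(5-hydroxypentyl)-1H-pyrrole-2-carboxylate; 4 (benzyloxymethyl)triphenylphosphonium chloride
Product: 5 methyl 4-[(E)-2-(benzyloxy)ethenyl]-1-(5-hydroxypentyl)-1H-pyrrole-2-carboxylate
Conditions: 4 (2.5 equiv), KOtBu, THF, 0 °C; then 3, 0 °C to rt; E isomer separated on Et3N-washed silica
Reagents that add atoms: none
Why: Wittig olefination with the alkoxymethylidene ylide (the excess covers the free hydroxyl); this ylide is not stereoselective, so both enol ether isomers should form and the E isomer is separated for the key step.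

Step 3
Reactants: 5 methyl 4-[(E)-2-(benzyloxy)ethenyl]-1-(5-hydroxypentyl)-1H-pyrrole-2-carboxylate
Product: 6 methyl 4-[(E)-2-(benzyloxy)ethenyl]-1-(5-oxopentyl)-1H-pyrrole-2-carboxylate
Conditions: Dess–Martin periodinane, pyridine, CH2Cl2, 0 °C to rt
Reagents that add atoms: none
Why: Dess–Martin oxidation of the primary alcohol; the pyridine buffer keeps the enol ether from hydrolysis and the ester-deactivated pyrrole is not attacked.

Step 4
Reactants: 6 methyl 4-[(E)-2-(benzyloxy)ethenyl]-1-(5-oxopentyl)-1H-pyrrole-2-carboxylate; 7 (triphenylphosphoranylidene)acetaldehyde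
Product: 8 methyl 4-[(E)-2-(benzyloxy)ethenyl]-1-[(5E)-7-oxohept-5-en-1-yl]-1H-pyrrole-2-carboxylate
Conditions: 7 (1.3 equiv), toluene, 70 °C
Reagents that add atoms: none
Why: Wittig homologation with the stabilised formylmethylene ylide, which gives the E enal and reacts with the aliphatic aldehyde faster than with the conjugated product.

Step 5
Reactants: 8 methyl 4-[(E)-2-(benzyloxy)ethenyl]-1-[(5E)-7-oxohept-5-en-1-yl]-1H-pyrrole-2-carboxylate
Product: 11 methyl (5S,6R,7R)-5-(benzyloxy)-6-formyl-4,5,6,7-tetrahydro-1,7-butanoindole-2-carboxylate, via iminium ion 9 (not isolated), via dearomatised cycloadduct 10 (not isolated)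
Conditions: (S)-2-[diphenyl(trimethylsilyloxy)methyl]pyrrolidine (20 mol%), PhCO2H (20 mol%), toluene (0.01 M), −20 °C to rt; aq. NaHCO3
Reagents that add atoms: none
Why: The amine and benzoic acid turn the enal into the E iminium ion 9, whose β-carbon is attacked by C7a, the far end of the 1-oxydiene C7a=C3a–C4=C5–OBn; the enamine so formed closes on C5 (in concert, or as a conjugate addition followed by addition to the oxocarbenium ion, with the same result) to give 10, and a proton shift from C7a to C4 plus hydrolysis release aromatic 11 and the catalyst. The closest known reactions are the diarylprolinol silyl ether catalysed Diels–Alder reactions of vinylindoles and vinylpyrroles with enals and the amine-catalysed intramolecular Diels–Alder reactions of trienals. Ring C closes in the 7-exo-trig sense (C7a onto the β-carbon, the N1 chain being the tether), and ring B is the six-membered cycloadduct ring, in stepwise terms a 6-(enolexo)-exo-trig closure of C6 onto C5. C7 is set by the catalyst, whose diphenyl(silyloxy)methyl group covers one face of the s-trans iminium ion so that C7a bonds from the open face (7R); C6 follows from the E enal (C7 and C6 trans, also the stable arrangement of the enolisable aldehyde); C5 follows from the endo placement of the iminium group, which the chain enforces because it reaches the in-plane N1 only from the exo side, together with the E enol ether (C5–O cis to the formyl group). The step needs attack at C7a and not at the other α-carbon, which the C2 ester blocks, and it needs cyclisation to outrun intermolecular addition and enol ether hydrolysis, which high dilution, the weak acid and the ester-tempered pyrrole favour.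

Step 6
Reactants: 11 methyl (5S,6R,7R)-5-(benzyloxy)-6-formyl-4,5,6,7-tetrahydro-1,7-butanoindole-2-carboxylate
Product: 12 methyl (5S,6R,7R)-5-(benzyloxy)-6-ethenyl-4,5,6,7-tetrahydro-1,7-butanoindole-2-carboxylate
Conditions: Ph3PCH3Br, KOtBu, THF, 0 °C; then 11, −78 to 0 °C
Reagents that add atoms: methyltriphenylphosphonium bromide, C[P+](c1ccccc1)(c1ccccc1)c1ccccc1.[Br-]
Why: Wittig methylenation; the reactive ylide adds at low temperature faster than it enolises the α-branched β-benzyloxy aldehyde, C6 already sits in its stable arrangement trans to the C7 chain, and the pyrrole ester is inert.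

Step 7
Reactants: 12 methyl (5S,6R,7R)-5-(benzyloxy)-6-ethenyl-4,5,6,7-tetrahydro-1,7-butanoindole-2-carboxylate
Product: 13 methyl (5S,6R,7R)-6-ethyl-5-hydroxy-4,5,6,7-tetrahydro-1,7-butanoindole-2-carboxylate
Conditions: H2 (1 atm), 10% Pd/C, EtOAc/EtOH, rt
Reagents that add atoms: none
Why: Heterogeneous hydrogenation saturates the vinyl group to the C6 ethyl and hydrogenolyses the benzyl ether to the C5 alcohol in one operation; the pyrrole-2-carboxylate is not reduced and no stereocentre is touched.

Step 8
Reactants: 13 methyl (5S,6R,7R)-6-ethyl-5-hydroxy-4,5,6,7-tetrahydro-1,7-butanoindole-2-carboxylate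
Product: 14 methyl (6R,7R)-6-ethyl-5-oxo-4,5,6,7-tetrahydro-1,7-butanoindole-2-carboxylate
Conditions: Dess–Martin periodinane, pyridine, CH2Cl2, 0 °C to rt
Reagents that add atoms: none
Why: Dess–Martin oxidation of the secondary alcohol gives the C5 ketone that activates C4; C6 keeps its configuration because the ethyl group is already trans to the C7 chain.

Step 9
Reactants: 15 ethyl (2S)-2-hydroxypropanoate (ethyl (S)-lactate)
Product: 16 ethyl (2S)-2-[(trifluoromethanesulfonyl)oxy]propanoate
Conditions: Tf2O, 2,6-lutidine, CH2Cl2, −78 to 0 °C; pentane/silica plug, used at once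
Reagents that add atoms: trifluoromethanesulfonic anhydride, O=S(=O)(OS(=O)(=O)C(F)(F)F)C(F)(F)F
Why: O-sulfonylation of the secondary alcohol with triflic anhydride and a hindered base; the stereocentre is not touched, so the S configuration of the lactate is kept.

Step 10
Reactants: 14 methyl (6R,7R)-6-ethyl-5-oxo-4,5,6,7-tetrahydro-1,7-butanoindole-2-carboxylate; 16 ethyl (2S)-2-[(trifluoromethanesulfonyl)oxy]propanoate
Product: 18 methyl (4S,6R,7R)-4-[(2S)-1-ethoxy-1-oxopropan-2-yl]-6-ethyl-5-oxo-4,5,6,7-tetrahydro-1,7-butanoindole-2-carboxylate, via sodium enolate 17 (not isolated)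
Conditions: NaN(SiMe3)2, THF, −78 °C; 16, −78 to −40 °C; AcOH; then DBU (0.2 equiv), CH2Cl2, rt
Reagents that add atoms: none
Why: Enolate alkylation: the base removes a C4 proton (the ketone α-position conjugated with the pyrrole and the less hindered side), and the soft enolate displaces the secondary triflate by SN2 with inversion, which gives the S side-chain centre (the descriptor is kept because the incoming carbon ranks below the ester carbon); C4 stays epimerisable, and the DBU equilibration should leave the side chain pseudo-equatorial, cis to the C6 ethyl group (4S).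

Step 11
Reactants: 18 methyl (4S,6R,7R)-4-[(2S)-1-ethoxy-1-oxopropan-2-yl]-6-ethyl-5-oxo-4,5,6,7-tetrahydro-1,7-butanoindole-2-carboxylate
Product: 20 γ-lactone (ring D) of (2S)-2-[(4S,5R,6R,7R)-6-ethyl-5-hydroxy-2-(methoxycarbonyl)-4,5,6,7-tetrahydro-1,7-butanoindol-4-yl]propanoic acid, via hydroxy ester 19 (not isolated)
Conditions: LiBH(s-Bu)3 (L-Selectride), THF, −78 °C to rt; aq. NH4Cl
Reagents that add atoms: none
Why: Hindered-hydride reduction: the bulky borohydride enters on the ring B face opposite the two flanking substituents at C4 and C6, so the C5 alkoxide forms cis to both (5R) and closes on the neighbouring ethyl ester to the cis-fused γ-lactone by intramolecular transesterification.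

Step 12
Reactants: 20 γ-lactone (ring D) of (2S)-2-[(4S,5R,6R,7R)-6-ethyl-5-hydroxy-2-(methoxycarbonyl)-4,5,6,7-tetrahydro-1,7-butanoindol-4-yl]propanoic acid
Product: 23 γ-lactone (ring D) of (2S)-2-[(4S,5R,6R,7R)-6-ethyl-5-hydroxy-4,5,6,7-tetrahydro-1,7-butanoindol-4-yl]propanoic acid, via dilithium hydroxy dicarboxylate 21 (not isolated), via lactone acid 22 (not isolated)
Conditions: LiOH, THF/MeOH/H2O, 50 °C; then CF3CO2H/CH2Cl2, rt; aq. NaHCO3
Reagents that add atoms: none
Why: Saponification followed by acid-promoted protodecarboxylation of the pyrrole-2-carboxylic acid (ipso protonation at C2, loss of CO2) while the opened ring D recloses under the acid; the ring D α-centre is not at risk, because hydroxide opens the lactone faster than it enolises it and a carboxylate α-proton is not acidic.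

Step 13
Reactants: 24 (S)-2-methylsuccinic acid
Product: 25 (3S)-3-methyloxolane-2,5-dione ((S)-2-methylsuccinic anhydride)
Conditions: AcCl, reflux; distillation
Reagents that add atoms: none
Why: Cyclodehydration of the 1,4-diacid to the five-membered anhydride by acetyl chloride; the stereocentre is not enolised under these acidic conditions.

Step 14
Reactants: 23 γ-lactone (ring D) of (2S)-2-[(4S,5R,6R,7R)-6-ethyl-5-hydroxy-4,5,6,7-tetrahydro-1,7-butanoindol-4-yl]propanoic acid; 25 (3S)-3-methyloxolane-2,5-dione
Product: 26 (2S)-2-methyl-4-oxo-4-[C2 of ring D lactone 23]butanoic acid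
Conditions: AlCl3 (2.2 equiv), CH2Cl2, −20 to 0 °C; cold dilute HCl
Reagents that add atoms: none
Why: Friedel–Crafts acylation: the only free pyrrole α-carbon (C2) attacks the less hindered anhydride carbonyl (the one next to CH2), which places the methyl-bearing carbon beside the free acid; no stereocentre is formed or touched.

Step 15
Reactants: 26 (2S)-2-methyl-4-oxo-4-[C2 of ring D lactone 23]butanoic acid
Product: 28 CNP0232452.1, ring D lactone 23 carrying at C2 a (2R,4S)-4-methyl-5-oxooxolan-2-yl group (ring E), via hydroxy acid 27 (not isolated)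
Conditions: RuCl[(R,R)-TsDPEN](p-cymene) (2 mol%), HCO2Na, H2O/MeOH, 40 °C; then AcOH, rt
Reagents that add atoms: none
Why: Noyori–Ikariya asymmetric transfer hydrogenation: the (R,R) catalyst delivers hydride to the face of the aryl ketone that gives the (R)-carbinol (reagent control, as for aryl alkyl ketones), and the γ-hydroxy acid lactonises with retention on mild acidification to ring E with methyl and pyrrole trans; aqueous formate keeps the medium near neutral so that the pyrrolylic C–O bond does not ionise.

Compound list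
1 | methyl 4-formyl-1H-pyrrole-2-carboxylate | COC(=O)c1cc(C=O)c[nH]1 | starting material
2 | 5-bromopentan-1-ol | OCCCCCBr | starting material
3 | methyl 4-formyl-1-(5-hydroxypentyl)-1H-pyrrole-2-carboxylate | COC(=O)c1cc(C=O)cn1CCCCCO | intermediate
4 | (benzyloxymethyl)triphenylphosphonium chloride | [Cl-].c1ccc(cc1)COC[P+](c1ccccc1)(c1ccccc1)c1ccccc1 | starting material
5 | methyl 4-[(E)-2-(benzyloxy)ethenyl]-1-(5-hydroxypentyl)-1H-pyrrole-2-carboxylate | COC(=O)c1cc(/C=C/OCc2ccccc2)cn1CCCCCO | intermediate
6 | methyl 4-[(E)-2-(benzyloxy)ethenyl]-1-(5-oxopentyl)-1H-pyrrole-2-carboxylate | COC(=O)c1cc(/C=C/OCc2ccccc2)cn1CCCCC=O | intermediate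
7 | (triphenylphosphoranylidene)acetaldehyde | O=CC=P(c1ccccc1)(c1ccccc1)c1ccccc1 | starting material
8 | methyl 4-[(E)-2-(benzyloxy)ethenyl]-1-[(5E)-7-oxohept-5-en-1-yl]-1H-pyrrole-2-carboxylate (key-step precursor) | COC(=O)c1cc(/C=C/OCc2ccccc2)cn1CCCC/C=C/C=O | intermediate
9 | iminium ion of 8 with (S)-2-[diphenyl(trimethylsilyloxy)methyl]pyrrolidine, benzoate salt | COC(=O)c1cc(/C=C/OCc2ccccc2)cn1CCCC/C=C/C=[N+]1CCC[C@H]1C(O[Si](C)(C)C)(c1ccccc1)c1ccccc1.[O-]C(=O)c1ccccc1 | intermediate, not isolated
10 | dearomatised cycloadduct as its catalyst iminium benzoate (C7a–C7 and C6–C5 formed, C7a–H, C3a=C4) | C(=[N+]1CCC[C@H]1C(O[Si](C)(C)C)(c1ccccc1)c1ccccc1)[C@H]1[C@@H](OCc2ccccc2)C=C2C=C(C(=O)OC)N3[C@H]2[C@@H]1CCCC3.[O-]C(=O)c1ccccc1 | intermediate, not isolated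
11 | methyl (5S,6R,7R)-5-(benzyloxy)-6-formyl-4,5,6,7-tetrahydro-1,7-butanoindole-2-carboxylate (key-step product) | O=C[C@H]1[C@@H](OCc2ccccc2)Cc2cc(C(=O)OC)n3c2[C@@H]1CCCC3 | intermediate
12 | methyl (5S,6R,7R)-5-(benzyloxy)-6-ethenyl-4,5,6,7-tetrahydro-1,7-butanoindole-2-carboxylate | C=C[C@H]1[C@@H](OCc2ccccc2)Cc2cc(C(=O)OC)n3c2[C@@H]1CCCC3 | intermediate
13 | methyl (5S,6R,7R)-6-ethyl-5-hydroxy-4,5,6,7-tetrahydro-1,7-butanoindole-2-carboxylate | CC[C@H]1[C@@H](O)Cc2cc(C(=O)OC)n3c2[C@@H]1CCCC3 | intermediate
14 | methyl (6R,7R)-6-ethyl-5-oxo-4,5,6,7-tetrahydro-1,7-butanoindole-2-carboxylate | CC[C@H]1C(=O)Cc2cc(C(=O)OC)n3c2[C@@H]1CCCC3 | intermediate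
15 | ethyl (2S)-2-hydroxypropanoate | CCOC(=O)[C@H](C)O | starting material
16 | ethyl (2S)-2-[(trifluoromethanesulfonyl)oxy]propanoate | CCOC(=O)[C@H](C)OS(=O)(=O)C(F)(F)F | intermediate
17 | sodium C4=C5 enolate of 14 | CC[C@H]1C([O-])=Cc2cc(C(=O)OC)n3c2[C@@H]1CCCC3.[Na+] | intermediate, not isolated
18 | methyl (4S,6R,7R)-4-[(2S)-1-ethoxy-1-oxopropan-2-yl]-6-ethyl-5-oxo-4,5,6,7-tetrahydro-1,7-butanoindole-2-carboxylate | CC[C@H]1C(=O)[C@@H]([C@H](C)C(=O)OCC)c2cc(C(=O)OC)n3c2[C@@H]1CCCC3 | intermediate
19 | methyl (4S,5R,6R,7R)-4-[(2S)-1-ethoxy-1-oxopropan-2-yl]-6-ethyl-5-hydroxy-4,5,6,7-tetrahydro-1,7-butanoindole-2-carboxylate (lithium alkoxide in the flask) | CC[C@H]1[C@@H](O)[C@@H]([C@H](C)C(=O)OCC)c2cc(C(=O)OC)n3c2[C@@H]1CCCC3 | intermediate, not isolated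
20 | γ-lactone (ring D) of (2S)-2-[(4S,5R,6R,7R)-6-ethyl-5-hydroxy-2-(methoxycarbonyl)-4,5,6,7-tetrahydro-1,7-butanoindol-4-yl]propanoic acid | CC[C@H]1[C@H]2OC(=O)[C@@H](C)[C@H]2c2cc(C(=O)OC)n3c2[C@@H]1CCCC3 | intermediate
21 | dilithium (2S)-2-[(4S,5R,6R,7R)-2-carboxylato-6-ethyl-5-hydroxy-4,5,6,7-tetrahydro-1,7-butanoindol-4-yl]propanoate | CC[C@H]1[C@@H](O)[C@@H]([C@H](C)C(=O)[O-])c2cc(C(=O)[O-])n3c2[C@@H]1CCCC3.[Li+].[Li+] | intermediate, not isolated
22 | ring D lactone 2-carboxylic acid (20 with CO2H in place of CO2CH3) | CC[C@H]1[C@H]2OC(=O)[C@@H](C)[C@H]2c2cc(C(=O)O)n3c2[C@@H]1CCCC3 | intermediate, not isolated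
23 | γ-lactone (ring D) of (2S)-2-[(4S,5R,6R,7R)-6-ethyl-5-hydroxy-4,5,6,7-tetrahydro-1,7-butanoindol-4-yl]propanoic acid | CC[C@H]1[C@H]2OC(=O)[C@@H](C)[C@H]2c2ccn3c2[C@@H]1CCCC3 | intermediate
24 | (S)-2-methylsuccinic acid | C[C@@H](CC(=O)O)C(=O)O | starting material
25 | (3S)-3-methyloxolane-2,5-dione | C[C@H]1CC(=O)OC1=O | intermediate
26 | (2S)-2-methyl-4-oxo-4-[C2 of ring D lactone 23]butanoic acid | CC[C@H]1[C@H]2OC(=O)[C@@H](C)[C@H]2c2cc(C(=O)C[C@H](C)C(=O)O)n3c2[C@@H]1CCCC3 | intermediate
27 | (2S,4R)-4-hydroxy-2-methyl-4-[C2 of ring D lactone 23]butanoic acid | CC[C@H]1[C@H]2OC(=O)[C@@H](C)[C@H]2c2cc([C@H](O)C[C@H](C)C(=O)O)n3c2[C@@H]1CCCC3 | intermediate, not isolated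
28 | CNP0232452.1 (4S,5R,6R,7R; ring D α-carbon S; ring E 2R,4S) | CC[C@H]1[C@H]2OC(=O)[C@@H](C)[C@H]2c2cc([C@H]3C[C@H](C)C(=O)O3)n3c2[C@@H]1CCCC3 | target

Total step count: 15 (13 in the main line plus the preparations of 16 and 25).
Longest linear sequence: 13 steps (steps 1–8, 10–12, 14 and 15).

Steps most likely to fail

Step 5. The cascade may stop after the first bond, if loss of the C7a proton outruns closure of ring B, or the enol ether may hydrolyse before it cyclises. The fallback sets out from 8 and makes the two bonds in separate operations. The same amine catalyst first gives the ring-C-closed conjugate adduct methyl (9R)-1-[(E)-2-(benzyloxy)ethenyl]-9-(2-oxoethyl)-6,7,8,9-tetrahydro-5H-pyrrolo[1,2-a]azepine-3-carboxylate F1, which is isolated. Condensation with pyrrolidine then gives its enamine F2. Trifluoroacetic acid at −20 °C protonates the enol ether at C4, and the enamine carbon C6 adds to the oxocarbenium carbon C5 (6-(enolexo)-exo-trig). Hydrolysis brings the route back at 11, with C6 again trans to C7 by equilibration of the aldehyde; the C5 centre is erased in step 8 in any case.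

Step 11. Equilibration at C4 may leave the side chain trans to the ethyl group, and the hydride then enters from the other face and gives a diastereomeric lactone. The fallback sets out from 18 and replaces the stoichiometric hydride by a transfer hydrogenation under dynamic kinetic conditions: RuCl(TsNCH2CH2NH2)(p-cymene), HCO2H/Et3N, 40 °C. C4 epimerises quickly in the amine buffer, and the bulky ruthenium hydride should reduce fastest the epimer in which both flanking substituents lie opposite the incoming hydride. Both C4 epimers are thereby funnelled to hydroxy ester 19, which lactonises, and the route is rejoined at 20. This fallback makes no new compound (F0).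

Step 15. Hydride transfer to the electron-rich 2-acylpyrrole carbonyl may be too slow, or the pyrrolylic C–O bond may ionise and erode the configuration at the ring E carbinol carbon. The fallback sets out from 26 and gives up reagent control: NaBH4 in MeOH at 0 °C followed by acetic acid gives 28 together with its epimer at the ring E carbinol carbon F3. The two are separated by chromatography. F3 is re-equilibrated through the pyrrole-stabilised cation with catalytic camphorsulfonic acid in CH2Cl2 and separated again, so that the material converges on 28.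

Further compounds
F1 | step 5 | methyl (9R)-1-[(E)-2-(benzyloxy)ethenyl]-9-(2-oxoethyl)-6,7,8,9-tetrahydro-5H-pyrrolo[1,2-a]azepine-3-carboxylate | COC(=O)c1cc(/C=C/OCc2ccccc2)c2n1CCCC[C@@H]2CC=O
F2 | step 5 | methyl (9R)-1-[(E)-2-(benzyloxy)ethenyl]-9-[(E)-2-(pyrrolidin-1-yl)ethenyl]-6,7,8,9-tetrahydro-5H-pyrrolo[1,2-a]azepine-3-carboxylate | COC(=O)c1cc(/C=C/OCc2ccccc2)c2n1CCCC[C@@H]2/C=C/N1CCCC1
F0 | step 11 | none | none
F3 | step 15 | epimer of 28 at the ring E carbinol carbon (ring E 2S,4S) | CC[C@H]1[C@H]2OC(=O)[C@@H](C)[C@H]2c2cc([C@@H]3C[C@H](C)C(=O)O3)n3c2[C@@H]1CCCC3
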